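**Plan**
- Retrosynthesis: the O–SO3H bond is cut first, then the C4–C5 bond of the oct-5-enyl chain (C1 = CH2O), which joins the allylic CH2 (C4) to the vinylic CH (C5) of the trisubstituted C5=C6 olefin.
- Enabling feature: C4 is an unbranched CH2 two carbons from the C2 stereocentre, so it can be the primary radical of a 4-(silyloxymethyl)heptanoic acid (the open form of a 5-substituted oxan-2-one ring); C5 is the sp2 CH of an (E)-iodoalkene on the cyclohexene half.
- Ring half: 2-methylcyclohexenone → conjugate methylation/enolate butynylation → enol triflate → methyl coupling → alkyne zipper → methylalumination/iodination.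
- Chain half: oxazolidinone glutarate → allylation → reduction to a temporary δ-lactone → hydroboration/Suzuki coupling with 3-bromofuran → silyloxy acid → N-hydroxyphthalimide ester.
- The halves are joined by a nickel-electrocatalytic decarboxylative alkenylation; desilylation and O-sulfation finish the route.
- Stereochemistry: ring C6 (R) from ligand-controlled conjugate addition, ring C1 (S) by alkylation anti to that methyl, chain C2 (S) from the oxazolidinone auxiliary, and the E olefin from syn carboalumination, retained in the coupling.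

Key step: step 13

Assumption: the target is taken as the free hydrogen sulfate as drawn; it would be liberated from its pyridinium salt only at the end, in cold dilute solution, and stored as a salt.

**Step 1**
Reactants: 1 2-methylcyclohex-2-en-1-one
Product: 3 trimethyl{[(3R)-2,3-dimethylcyclohex-1-en-1-yl]oxy}silane, via aluminium enolate 2 (not isolated)
Conditions: Me3Al, CuTC (cat.), chiral phosphoramidite L* (cat.; enantiomer that gives 3R), Et2O, −30 °C; then TMSOTf, THF, −30 → 0 °C
Reagents that add atoms: trimethylaluminium, C[Al](C)C; trimethylsilyl trifluoromethanesulfonate, C[Si](C)(C)OS(=O)(=O)C(F)(F)F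
Why: Copper-catalysed asymmetric conjugate addition of the methylaluminium reagent to the α-substituted enone should set C3 (R) under ligand control, and O-silylation of the aluminium enolate fixes the tetrasubstituted enolate regiochemistry for the next step.

**Step 2**
Reactants: 3 trimethyl{[(3R)-2,3-dimethylcyclohex-1-en-1-yl]oxy}silane; 4 1-bromobut-2-yne
Product: 6 (2S,3R)-2-(but-2-yn-1-yl)-2,3-dimethylcyclohexan-1-one, via lithium enolate 5 (not isolated)
Conditions: MeLi, THF, 0 °C → rt; then DMPU, 4, −78 → −20 °C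
Reagents that add atoms: none
Why: Methyllithium cleaves the silyl enol ether to the regiodefined lithium enolate, and enolate C-alkylation by the propargylic bromide should occur anti to the C3 methyl (held pseudoaxial by A(1,2) strain with the C2 methyl), placing the new chain trans to it (2S).

**Step 3**
Reactants: 6 (2S,3R)-2-(but-2-yn-1-yl)-2,3-dimethylcyclohexan-1-one
Product: 8 (5R,6S)-6-(but-2-yn-1-yl)-5,6-dimethylcyclohex-1-en-1-yl trifluoromethanesulfonate, via potassium enolate 7 (not isolated)
Conditions: KHMDS, THF, −78 °C; then PhNTf2, −78 → 0 °C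
Reagents that add atoms: N-phenylbis(trifluoromethanesulfonimide), O=S(=O)(N(c1ccccc1)S(=O)(=O)C(F)(F)F)C(F)(F)F
Why: Only C6 of the ketone carries α-hydrogens, so enol triflate formation can give a single regioisomer and the quaternary centre cannot epimerise.

**Step 4**
Reactants: 8 (5R,6S)-6-(but-2-yn-1-yl)-5,6-dimethylcyclohex-1-en-1-yl trifluoromethanesulfonate
Product: 9 (5R,6S)-6-(but-2-yn-1-yl)-1,5,6-trimethylcyclohex-1-ene
Conditions: MeMgBr, Fe(acac)3 (cat.), THF/NMP, −20 → 0 °C
Reagents that add atoms: methylmagnesium bromide, C[Mg]Br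
Why: Iron-catalysed Kumada-type cross-coupling of the alkenyl triflate with the methyl Grignard reagent should replace OTf by CH3 without moving the double bond, the internal alkyne being inert at this temperature.

**Step 5**
Reactants: 9 (5R,6S)-6-(but-2-yn-1-yl)-1,5,6-trimethylcyclohex-1-ene
Product: 11 (5R,6S)-6-(but-3-yn-1-yl)-1,5,6-trimethylcyclohex-1-ene, via potassium acetylide 10 (not isolated)
Conditions: KH, 1,3-diaminopropane (KAPA), 0 °C → rt; then H2O, 0 °C
Reagents that add atoms: none
Why: In the alkyne zipper reaction the amide base equilibrates the internal alkyne through allenes until the terminal acetylide forms irreversibly, the quaternary carbon blocks migration into the ring, and neither stereocentre is acidic.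

**Step 6**
Reactants: 11 (5R,6S)-6-(but-3-yn-1-yl)-1,5,6-trimethylcyclohex-1-ene
Product: 13 (5R,6S)-6-[(3E)-4-iodo-3-methylbut-3-en-1-yl]-1,5,6-trimethylcyclohex-1-ene, via alkenylalane 12 (not isolated)
Conditions: Me3Al, Cp2ZrCl2 (cat.), CH2Cl2, 0 °C → rt; then I2, THF, −30 → 0 °C
Reagents that add atoms: trimethylaluminium, C[Al](C)C; iodine, II
Why: Zirconium-catalysed carboalumination (Negishi) adds CH3–Al syn across the terminal alkyne with methyl on the internal carbon, and iodinolysis of the C–Al bond with retention should give the (E)-iodoalkene while the trisubstituted ring olefin stays untouched.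

**Step 7**
Reactants: 14 (4S)-4-benzyl-1,3-oxazolidin-2-one; 15 methyl 5-chloro-5-oxopentanoate
Product: 17 methyl 5-[(4S)-4-benzyl-2-oxo-1,3-oxazolidin-3-yl]-5-oxopentanoate, via N-lithio oxazolidinone 16 (not isolated)
Conditions: n-BuLi, THF, −78 °C; then 15, −78 → 0 °C
Reagents that add atoms: none
Why: N-acylation of the lithiated oxazolidinone by the acid chloride is much faster than attack on the methyl ester.

**Step 8**
Reactants: 17 methyl 5-[(4S)-4-benzyl-2-oxo-1,3-oxazolidin-3-yl]-5-oxopentanoate; 18 3-iodoprop-1-ene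
Product: 20 methyl (4R)-4-{[(4S)-4-benzyl-2-oxo-1,3-oxazolidin-3-yl]carbonyl}hept-6-enoate, via sodium enolate 19 (not isolated)
Conditions: NaHMDS, THF, −78 °C; then 18, −78 → −45 °C
Reagents that add atoms: none
Why: In this Evans asymmetric alkylation the chelated (Z)-enolate forms at the more acidic imide α-position rather than at the ester and should be allylated on the face opposite the benzyl group, setting the future C2 centre (4R here).

**Step 9**
Reactants: 20 methyl (4R)-4-{[(4S)-4-benzyl-2-oxo-1,3-oxazolidin-3-yl]carbonyl}hept-6-enoate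
Product: 22 (5R)-5-(prop-2-en-1-yl)oxan-2-one, via hydroxy ester 21 (not isolated)
Conditions: NaBH4, THF/H2O, 0 °C → rt; then PPTS (cat.), PhMe, 50 °C
Reagents that add atoms: none
Why: Borohydride in aqueous THF reduces the activated exocyclic imide carbonyl to the primary alcohol and releases the auxiliary while the methyl ester survives, and acid-catalysed lactonisation then closes the six-membered lactone as a temporary ring masking both the hydroxyl and the carboxyl group.

**Step 10**
Reactants: 22 (5R)-5-(prop-2-en-1-yl)oxan-2-one; 23 3-bromofuran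
Product: 25 (5S)-5-[3-(furan-3-yl)propyl]oxan-2-one, via alkylborane 24 (not isolated)
Conditions: 9-BBN, THF, 0 °C → rt; then 23, PdCl2(dppf) (cat.), K3PO4 (aq), DMF, 50 °C; work-up at pH 4
Reagents that add atoms: none
Why: 9-BBN hydroborates the monosubstituted alkene anti-Markovnikov faster than it reduces the lactone, and B-alkyl Suzuki–Miyaura coupling of the alkylborane with the heteroaryl bromide should form the sp3–sp2 bond without touching the stereocentre (the descriptor changes only through priorities).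

**Step 11**
Reactants: 25 (5S)-5-[3-(furan-3-yl)propyl]oxan-2-one
Product: 28 (4S)-4-({[tert-butyl(dimethyl)silyl]oxy}methyl)-7-(furan-3-yl)heptanoic acid, via potassium hydroxy carboxylate 26 (not isolated), via bis-silyl derivative 27 (not isolated)
Conditions: KOH, MeOH/H2O, rt, evaporate; TBSCl, imidazole, DMF, rt; then K2CO3, MeOH/THF/H2O, rt, acidify to pH 4–5
Reagents that add atoms: potassium hydroxide, [K+].[OH-]; tert-butyldimethylsilyl chloride, CC(C)(C)[Si](C)(C)Cl
Why: Saponification opens the temporary lactone, silylation caps both oxygens, and the far more labile silyl ester is then cleaved selectively by mild base, which is the standard lactone to silyloxy acid sequence.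

**Step 12**
Reactants: 28 (4S)-4-({[tert-butyl(dimethyl)silyl]oxy}methyl)-7-(furan-3-yl)heptanoic acid
Product: 29 1,3-dioxo-1,3-dihydro-2H-isoindol-2-yl (4S)-4-({[tert-butyl(dimethyl)silyl]oxy}methyl)-7-(furan-3-yl)heptanoate
Conditions: N-hydroxyphthalimide, DIC, DMAP (cat.), CH2Cl2, rt
Reagents that add atoms: N-hydroxyphthalimide, O=C1c2ccccc2C(=O)N1O
Why: Carbodiimide (Steglich-type) esterification installs the redox-active ester, the activating group that leaves as CO2 and phthalimide in the coupling.

**Step 13**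
Reactants: 13 (5R,6S)-6-[(3E)-4-iodo-3-methylbut-3-en-1-yl]-1,5,6-trimethylcyclohex-1-ene; 29 1,3-dioxo-1,3-dihydro-2H-isoindol-2-yl (4S)-4-({[tert-butyl(dimethyl)silyl]oxy}methyl)-7-(furan-3-yl)heptanoate
Product: 30 tert-butyl{[(2S,5E)-2-[3-(furan-3-yl)propyl]-6-methyl-8-[(1S,6R)-1,2,6-trimethylcyclohex-2-en-1-yl]oct-5-en-1-yl]oxy}dimethylsilane
Conditions: NiCl2·6H2O (cat.), 2,2′-bipyridine (cat.), AgNO3 (substoichiometric, silver-coated cathode formed in situ), LiCl, DMF, Mg anode/RVC cathode, constant current, rt, undivided cell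
Reagents that add atoms: none
Why: Cathodically generated low-valent Ni(bpy) inserts into the C–I bond of 13 with retention of the E geometry, while single-electron reduction of ester 29 triggers N–O cleavage and loss of CO2 to give the primary C4 radical, which is captured by the alkenyl–Ni(II) species so that reductive elimination from Ni(III) forms the C4–C5 bond, the magnesium anode supplying the electrons. The closest known reaction type is the nickel-electrocatalytic decarboxylative alkenylation of N-hydroxyphthalimide esters with iodoalkenes used for modular polyene assembly. No ring is closed and no stereocentre is formed; the C2 centre lies two carbons from the radical and the ring centres are remote, so all three should be carried through unchanged. The step needs cross- over homo-coupling and retention of the C5=C6 geometry: the two partners enter the nickel cycle by different elementary steps (two-electron oxidative addition versus radical capture), which favours the cross product, and a modest excess of 13 with the silver-coated cathode should suppress direct reduction of 29 to the alkane. The primary radical has no 5- or 6-membered cyclisation open to it and no activated C–H within reach of a 1,5-hydrogen shift, and the silyl ether, furan and ring olefin are inert at the potential used.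

**Step 14**
Reactants: 30 tert-butyl{[(2S,5E)-2-[3-(furan-3-yl)propyl]-6-methyl-8-[(1S,6R)-1,2,6-trimethylcyclohex-2-en-1-yl]oct-5-en-1-yl]oxy}dimethylsilane
Product: 31 (2S,5E)-2-[3-(furan-3-yl)propyl]-6-methyl-8-[(1S,6R)-1,2,6-trimethylcyclohex-2-en-1-yl]oct-5-en-1-ol
Conditions: TBAF, THF, 0 °C → rt
Reagents that add atoms: none
Why: Fluoride-mediated desilylation cleaves only the Si–O bond, the olefins and the furan being inert.

**Step 15**
Reactants: 31 (2S,5E)-2-[3-(furan-3-yl)propyl]-6-methyl-8-[(1S,6R)-1,2,6-trimethylcyclohex-2-en-1-yl]oct-5-en-1-ol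
Product: 33 (2S,5E)-2-[3-(furan-3-yl)propyl]-6-methyl-8-[(1S,6R)-1,2,6-trimethylcyclohex-2-en-1-yl]oct-5-en-1-yl hydrogen sulfate (CNP0316188.3), via pyridinium sulfate salt 32 (not isolated)
Conditions: SO3·pyridine, pyridine, rt; then H+-form cation-exchange resin, MeOH/H2O, 0 °C
Reagents that add atoms: sulfur trioxide–pyridine complex, [O-]S(=O)(=O)[n+]1ccccc1
Why: O-sulfation of the primary alcohol by the SO3–amine complex is far faster at room temperature than electrophilic sulfonation of the furan, and proton exchange of the pyridinium salt gives the hydrogen sulfate.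

**Compound list**
1 | 2-methylcyclohex-2-en-1-one | CC1=CCCCC1=O | starting material
2 | dimethylaluminium (3R)-2,3-dimethylcyclohex-1-en-1-olate | C[C@@H]1CCCC(O[Al](C)C)=C1C | intermediate
3 | trimethyl{[(3R)-2,3-dimethylcyclohex-1-en-1-yl]oxy}silane | C[C@@H]1CCCC(O[Si](C)(C)C)=C1C | intermediate
4 | 1-bromobut-2-yne | CC#CCBr | starting material
5 | lithium (3R)-2,3-dimethylcyclohex-1-en-1-olate | C[C@@H]1CCCC(O[Li])=C1C | intermediate
6 | (2S,3R)-2-(but-2-yn-1-yl)-2,3-dimethylcyclohexan-1-one | O=C1CCC[C@@H](C)[C@]1(C)CC#CC | intermediate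
7 | potassium (5R,6S)-6-(but-2-yn-1-yl)-5,6-dimethylcyclohex-1-en-1-olate | [K]OC1=CCC[C@@H](C)[C@]1(C)CC#CC | intermediate
8 | (5R,6S)-6-(but-2-yn-1-yl)-5,6-dimethylcyclohex-1-en-1-yl trifluoromethanesulfonate | O=S(=O)(OC1=CCC[C@@H](C)[C@]1(C)CC#CC)C(F)(F)F | intermediate
9 | (5R,6S)-6-(but-2-yn-1-yl)-1,5,6-trimethylcyclohex-1-ene | CC1=CCC[C@@H](C)[C@]1(C)CC#CC | intermediate
10 | {4-[(1S,6R)-1,2,6-trimethylcyclohex-2-en-1-yl]but-1-yn-1-yl}potassium | CC1=CCC[C@@H](C)[C@]1(C)CCC#C[K] | intermediate
11 | (5R,6S)-6-(but-3-yn-1-yl)-1,5,6-trimethylcyclohex-1-ene | CC1=CCC[C@@H](C)[C@]1(C)CCC#C | intermediate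
12 | dimethyl{(1E)-2-methyl-4-[(1S,6R)-1,2,6-trimethylcyclohex-2-en-1-yl]but-1-en-1-yl}alumane | CC1=CCC[C@@H](C)[C@]1(C)CC/C(C)=C/[Al](C)C | intermediate
13 | (5R,6S)-6-[(3E)-4-iodo-3-methylbut-3-en-1-yl]-1,5,6-trimethylcyclohex-1-ene | CC1=CCC[C@@H](C)[C@]1(C)CC/C(C)=C/I | intermediate
14 | (4S)-4-benzyl-1,3-oxazolidin-2-one | O=C1N[C@@H](Cc2ccccc2)CO1 | starting material
15 | methyl 5-chloro-5-oxopentanoate | COC(=O)CCCC(Cl)=O | starting material
16 | lithium (4S)-4-benzyl-2-oxo-1,3-oxazolidin-3-ide | [Li]N1[C@@H](Cc2ccccc2)COC1=O | intermediate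
17 | methyl 5-[(4S)-4-benzyl-2-oxo-1,3-oxazolidin-3-yl]-5-oxopentanoate | COC(=O)CCCC(=O)N1[C@@H](Cc2ccccc2)COC1=O | intermediate
18 | 3-iodoprop-1-ene | C=CCI | starting material
19 | sodium (1Z)-1-[(4S)-4-benzyl-2-oxo-1,3-oxazolidin-3-yl]-5-methoxy-5-oxopent-1-en-1-olate | COC(=O)CC/C=C(\O[Na])N1[C@@H](Cc2ccccc2)COC1=O | intermediate
20 | methyl (4R)-4-{[(4S)-4-benzyl-2-oxo-1,3-oxazolidin-3-yl]carbonyl}hept-6-enoate | COC(=O)CC[C@H](CC=C)C(=O)N1[C@@H](Cc2ccccc2)COC1=O | intermediate
21 | methyl (4R)-4-(hydroxymethyl)hept-6-enoate | COC(=O)CC[C@H](CC=C)CO | intermediate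
22 | (5R)-5-(prop-2-en-1-yl)oxan-2-one | O=C1CC[C@H](CC=C)CO1 | intermediate
23 | 3-bromofuran | Brc1ccoc1 | starting material
24 | (5S)-5-[3-(9-borabicyclo[3.3.1]nonan-9-yl)propyl]oxan-2-one | O=C1CC[C@H](CCCB2C3CCCC2CCC3)CO1 | intermediate
25 | (5S)-5-[3-(furan-3-yl)propyl]oxan-2-one | O=C1CC[C@H](CCCc2ccoc2)CO1 | intermediate
26 | potassium (4S)-7-(furan-3-yl)-4-(hydroxymethyl)heptanoate | [K+].[O-]C(=O)CC[C@H](CCCc1ccoc1)CO | intermediate
27 | tert-butyldimethylsilyl (4S)-4-({[tert-butyl(dimethyl)silyl]oxy}methyl)-7-(furan-3-yl)heptanoate | CC(C)(C)[Si](C)(C)OC(=O)CC[C@H](CCCc1ccoc1)CO[Si](C)(C)C(C)(C)C | intermediate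
28 | (4S)-4-({[tert-butyl(dimethyl)silyl]oxy}methyl)-7-(furan-3-yl)heptanoic acid | OC(=O)CC[C@H](CCCc1ccoc1)CO[Si](C)(C)C(C)(C)C | intermediate
29 | 1,3-dioxo-1,3-dihydro-2H-isoindol-2-yl (4S)-4-({[tert-butyl(dimethyl)silyl]oxy}methyl)-7-(furan-3-yl)heptanoate | O=C(CC[C@H](CCCc1ccoc1)CO[Si](C)(C)C(C)(C)C)ON1C(=O)c2ccccc2C1=O | intermediate
30 | tert-butyl{[(2S,5E)-2-[3-(furan-3-yl)propyl]-6-methyl-8-[(1S,6R)-1,2,6-trimethylcyclohex-2-en-1-yl]oct-5-en-1-yl]oxy}dimethylsilane | CC1=CCC[C@@H](C)[C@]1(C)CC/C(C)=C/CC[C@H](CCCc1ccoc1)CO[Si](C)(C)C(C)(C)C | intermediate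
31 | (2S,5E)-2-[3-(furan-3-yl)propyl]-6-methyl-8-[(1S,6R)-1,2,6-trimethylcyclohex-2-en-1-yl]oct-5-en-1-ol | CC1=CCC[C@@H](C)[C@]1(C)CC/C(C)=C/CC[C@H](CCCc1ccoc1)CO | intermediate
32 | pyridinium (2S,5E)-2-[3-(furan-3-yl)propyl]-6-methyl-8-[(1S,6R)-1,2,6-trimethylcyclohex-2-en-1-yl]oct-5-en-1-yl sulfate | CC1=CCC[C@@H](C)[C@]1(C)CC/C(C)=C/CC[C@H](CCCc1ccoc1)COS(=O)(=O)[O-].c1cc[nH+]cc1 | intermediate
33 | (2S,5E)-2-[3-(furan-3-yl)propyl]-6-methyl-8-[(1S,6R)-1,2,6-trimethylcyclohex-2-en-1-yl]oct-5-en-1-yl hydrogen sulfate (CNP0316188.3) | CC1=CCC[C@@H](C)[C@]1(C)CC/C(C)=C/CC[C@H](CCCc1ccoc1)COS(=O)(=O)O | target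

**Totals**
Total step count: 15.
Longest linear sequence: 9 steps (steps 1–6 then 13–15; the chain half, steps 7–12 then 13–15, is equally long).

**Steps most likely to fail**

Step 13. The electrolysis may fail through homodimerisation of the iodoalkene, reduction of the radical to the alkane before nickel captures it, or stalling of the cathodic cycle. The same C4–C5 bond would then be made by a palladium-catalysed Negishi sp3–sp2 coupling. The fallback sets out from acid 28. Esterification with N-hydroxypyridine-2-thione (DCC, CH2Cl2, dark) should give the Barton ester 2-thioxopyridin-1(2H)-yl (4S)-4-({[tert-butyl(dimethyl)silyl]oxy}methyl)-7-(furan-3-yl)heptanoate F1. Its photolysis in the presence of iodoform (Barton decarboxylative iodination) should give tert-butyl{[(2S)-5-(furan-3-yl)-2-(2-iodoethyl)pentyl]oxy}dimethylsilane F2. Zinc insertion (Zn dust, LiCl, THF) would give {(3S)-3-({[tert-butyl(dimethyl)silyl]oxy}methyl)-6-(furan-3-yl)hexyl}zinc iodide F3, and coupling with iodoalkene 13 [PdCl2(dppf), THF, rt] comes back to the route at 30.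

Step 5. The strongly basic amide may cause migration of the ring double bond, or the isomerisation may stop at allene or internal alkyne isomers. The alkyne would then be built from an allyl group instead. The fallback sets out from silyl enol ether 3. Cleavage to enolate 5 and alkylation with allyl bromide should give (2S,3R)-2,3-dimethyl-2-(prop-2-en-1-yl)cyclohexan-1-one F4. Deprotonation (KHMDS) to potassium (5R,6S)-5,6-dimethyl-6-(prop-2-en-1-yl)cyclohex-1-en-1-olate F5 and triflation (PhNTf2) would give (5R,6S)-5,6-dimethyl-6-(prop-2-en-1-yl)cyclohex-1-en-1-yl trifluoromethanesulfonate F6. Iron-catalysed methylation as in step 4 gives (5R,6S)-1,5,6-trimethyl-6-(prop-2-en-1-yl)cyclohex-1-ene F7. 9-BBN should add only to the monosubstituted alkene to give 9-{3-[(1S,6R)-1,2,6-trimethylcyclohex-2-en-1-yl]propyl}-9-borabicyclo[3.3.1]nonane F8, which is oxidised (NaOH, H2O2) to 3-[(1S,6R)-1,2,6-trimethylcyclohex-2-en-1-yl]propan-1-ol F9. Dess–Martin oxidation gives 3-[(1S,6R)-1,2,6-trimethylcyclohex-2-en-1-yl]propanal F10, and Seyferth–Gilbert homologation with the Ohira–Bestmann reagent (K2CO3, MeOH) comes back to the route at 11.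

Step 9. Hydride delivery may be unselective (endocyclic attack that opens the oxazolidinone ring, or partial reduction of the methyl ester), or ring closure may be incomplete. The auxiliary would then be removed hydrolytically and the acid reduced separately. The fallback sets out from imide 20. Cleavage with LiOH/H2O2 (THF/H2O, 0 °C, short time) should give (2R)-5-methoxy-5-oxo-2-(prop-2-en-1-yl)pentanoic acid F11. Activation with isobutyl chloroformate and N-methylmorpholine gives the mixed anhydride 2-methylpropyl (2R)-5-methoxy-5-oxo-2-(prop-2-en-1-yl)pentanoyl carbonate F12, and NaBH4 reduces it chemoselectively to hydroxy ester 21, which is lactonised as in step 9 and so comes back to the route at 22.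

**Further compounds**
F1 | step 13 | 2-thioxopyridin-1(2H)-yl (4S)-4-({[tert-butyl(dimethyl)silyl]oxy}methyl)-7-(furan-3-yl)heptanoate | S=c1ccccn1OC(=O)CC[C@H](CCCc1ccoc1)CO[Si](C)(C)C(C)(C)C
F2 | step 13 | tert-butyl{[(2S)-5-(furan-3-yl)-2-(2-iodoethyl)pentyl]oxy}dimethylsilane | ICC[C@H](CCCc1ccoc1)CO[Si](C)(C)C(C)(C)C
F3 | step 13 | {(3S)-3-({[tert-butyl(dimethyl)silyl]oxy}methyl)-6-(furan-3-yl)hexyl}zinc iodide | I[Zn]CC[C@H](CCCc1ccoc1)CO[Si](C)(C)C(C)(C)C
F4 | step 5 | (2S,3R)-2,3-dimethyl-2-(prop-2-en-1-yl)cyclohexan-1-one | O=C1CCC[C@@H](C)[C@]1(C)CC=C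
F5 | step 5 | potassium (5R,6S)-5,6-dimethyl-6-(prop-2-en-1-yl)cyclohex-1-en-1-olate | [K]OC1=CCC[C@@H](C)[C@]1(C)CC=C
F6 | step 5 | (5R,6S)-5,6-dimethyl-6-(prop-2-en-1-yl)cyclohex-1-en-1-yl trifluoromethanesulfonate | O=S(=O)(OC1=CCC[C@@H](C)[C@]1(C)CC=C)C(F)(F)F
F7 | step 5 | (5R,6S)-1,5,6-trimethyl-6-(prop-2-en-1-yl)cyclohex-1-ene | CC1=CCC[C@@H](C)[C@]1(C)CC=C
F8 | step 5 | 9-{3-[(1S,6R)-1,2,6-trimethylcyclohex-2-en-1-yl]propyl}-9-borabicyclo[3.3.1]nonane | CC1=CCC[C@@H](C)[C@]1(C)CCCB2C3CCCC2CCC3
F9 | step 5 | 3-[(1S,6R)-1,2,6-trimethylcyclohex-2-en-1-yl]propan-1-ol | CC1=CCC[C@@H](C)[C@]1(C)CCCO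
F10 | step 5 | 3-[(1S,6R)-1,2,6-trimethylcyclohex-2-en-1-yl]propanal | CC1=CCC[C@@H](C)[C@]1(C)CCC=O
F11 | step 9 | (2R)-5-methoxy-5-oxo-2-(prop-2-en-1-yl)pentanoic acid | COC(=O)CC[C@H](CC=C)C(O)=O
F12 | step 9 | 2-methylpropyl (2R)-5-methoxy-5-oxo-2-(prop-2-en-1-yl)pentanoyl carbonate | COC(=O)CC[C@H](CC=C)C(=O)OC(=O)OCC(C)C
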